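Late in the dawn run the target falls while the reading of starting material holds still. Starting material reads 2% at 8.00 d and 2% at 15.0 d, yet target drops from 32% to 22%, a fall of 10 percentage points, which is larger than the scatter of 2 points. A repeat therefore has to keep reading target after the reading of starting material has levelled.

| flask | starting material | temperature | remark | time |
|---|---|---|---|---|
| winter | 0.050 M | 6 °C | run made earlier |  |
| dawn | 0.075 M | 20 °C | run made earlier |  |
| cedar | 0.10 M |  | at 25 °C until 10 d, from then on at 0 °C | 20 d |
| ash | 0.10 M | 25 °C |  | 20 d |
| birch | 0.10 M | 0 °C |  | 20 d |

- winter (time / d: target / %, starting material / %): 8.00: 24, 64; 15.0: 37, 46; 25.0: 44, 22; 30.0: 40, 18; 40.0: 41, 11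
- dawn (time / d: target / %, starting material / %): 1.25: 30, 59; 2.50: 36, 36; 5.00: 42, 12; 8.00: 32, 2; 15.0: 22, 2

(readings scatter by 2 percentage points)

- what may be going on: starting material -> target; starting material -> side product; target <-> isomer of the product

* the flask with the highest amount of target, in percent of the starting material charged ("all alike" if they lie within 1.5 percentage points) (cedar / ash / birch / all alike)
* final target, as a percentage of the starting material charged, in cedar
* final target, as a percentage of the starting material charged, in ash
* final target, as a percentage of the starting material charged, in birch

The next run hangs on one choice: whether a flask left warm can be trusted to hold target. Here the use of starting material is taken as first order in starting material, and the loss of target as first order in target, so percentages are carried from one charge to another. The first dawn reading gives the selectivity s, target formed per starting material used, as a reading with its scatter: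

s = 0.732

Dawn's last reading gives 0.307 for the target share φ, target over s times the part converted, and the reading before it gave 0.446. The share was thus smaller at the last reading, and dawn holds no later reading of it. For a fully converted flask, dawn's last share gives a line:

φ × s = 22.5%

Ash stands at 25 °C, warmer than dawn, and runs longer, so this reckoning puts ash below the line. Cedar should be read for target and isomer at 10 d, just before it is cooled.

The forecast differs for ash, which it sets at 22%, with 22% for cedar, 26% for birch and birch as the richest flask: “At equilibrium, target is about 27% of target plus isomer, or about 22% of charge.”

The flasks end at 15.2% in cedar, 12.2% in ash and 24.6% in birch, so birch holds more target than the other two.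

    starting material → target (k = 0.0250 h⁻¹, Ea = 97.0 kJ mol⁻¹)
    starting material → side product (k = 0.00860 h⁻¹, Ea = 98.0 kJ mol⁻¹)
    target ⇌ isomer of the product (K = 5.20, k = 0.0110 h⁻¹, Ea = 93.0 kJ mol⁻¹, ΔH = −50.0 kJ mol⁻¹)
    (constants at 25 °C)

Ash lies 9.8 points under the forecast, and left to 200 d it still holds 12.0%. The target share of ash is 0.167, smaller than dawn's last 0.307. The cedar flask read at 8.0 d holds 20.1% target, a share of 0.275.

The readings stem from a simulated flask with made-up constants, and the scatter is random.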